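**Plan**

- Retrosynthetic cuts, in order: the two aryl O–Si bonds; C4–H (carbinol back to the C4 ketone); C2–C3 of ring C (back to a diazo carbon C3 and the OCH2 of an aryl benzyl ether); O1–C2 (phenol plus ring B carbinol); C8–prenyl.
- Forward: ring A is bought as an acetophenone that already holds C4 and C3. Prenyl goes on C8, O5 is silylated, O1 is benzylated with the ring B carbinol, C3 becomes a diazo carbon, and ring C is closed last by C2–C3 bond formation. Reduction at C4 and desilylation finish the route.
- Enabling feature: C2 carries both the ring oxygen O1 and the electron-rich ring B. In the open precursor it is therefore the CH2 of an aryl benzyl ether, a hydridic C–H bond lying 1,6 to C3, which a rhodium carbenoid at C3 can enter to close ring C.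
- Stereochemistry: C2 (S) comes from a chiral dirhodium carboxylate that selects one enantiotopic benzylic hydrogen. C4 (R, hydroxyl trans to the C2 aryl group) comes from catalyst control in a CBS reduction of the ketone.

Key step: step 6

Remark on the structure: the target is the 2,4-trans flavan-4-ol, (2S,4R).
Remark on the chemistry: the sense of induction of a chiral dirhodium carboxylate in step 6 cannot be predicted safely for this substrate. Which enantiomer of Rh2(BSP)4 gives the 2S series is to be established on the first run.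
Assumption: compounds 1, 2 and 5 are taken as commercial.

**Step 1**
Reactants: 1 1-(2,6-dihydroxy-4-methoxyphenyl)ethan-1-one; 2 1-bromo-3-methylbut-2-ene (prenyl bromide)
Product: 3 1-[2,6-dihydroxy-4-methoxy-3-(3-methylbut-2-en-1-yl)phenyl]ethan-1-one
Conditions: 10 % aq KOH, 0 °C → rt
Reagents that add atoms: none
Why: Direct nuclear prenylation, the C-alkylation of an ambident phenoxide by an allylic halide, is favoured in water, where the oxygen is shielded by hydrogen bonding, and since the two free ring positions of 1 are equivalent by symmetry a single mono C-prenyl isomer should result.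

**Step 2**
Reactants: 3 1-[2,6-dihydroxy-4-methoxy-3-(3-methylbut-2-en-1-yl)phenyl]ethan-1-one
Product: 4 1-[2-hydroxy-4-methoxy-3-(3-methylbut-2-en-1-yl)-6-(triisopropylsilyloxy)phenyl]ethan-1-one
Conditions: TIPSCl, imidazole, DMF, 0 °C → rt
Reagents that add atoms: triisopropylsilyl chloride, CC(C)[Si](Cl)(C(C)C)C(C)C
Why: Silylation of a phenol with a bulky chlorosilane should take place at the hydroxyl that has only the acetyl group as neighbour rather than at the hydroxyl wedged between acetyl and prenyl, after which the remaining hydroxyl is held in a hydrogen bond to the carbonyl and resists a second silylation.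

**Step 3**
Reactants: 5 4-(tert-butyldimethylsilyloxy)benzaldehyde
Product: 6 [4-(tert-butyldimethylsilyloxy)phenyl]methanol
Conditions: NaBH4, MeOH, 0 °C
Reagents that add atoms: none
Why: Borohydride reduction of an aromatic aldehyde to the primary benzylic alcohol is fast at 0 °C and should leave the aryl silyl ether untouched.

**Step 4**
Reactants: 4 1-[2-hydroxy-4-methoxy-3-(3-methylbut-2-en-1-yl)-6-(triisopropylsilyloxy)phenyl]ethan-1-one; 6 [4-(tert-butyldimethylsilyloxy)phenyl]methanol
Product: 7 1-[2-{[4-(tert-butyldimethylsilyloxy)phenyl]methoxy}-4-methoxy-3-(3-methylbut-2-en-1-yl)-6-(triisopropylsilyloxy)phenyl]ethan-1-one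
Conditions: PPh3, DIAD, THF, 0 °C → rt
Reagents that add atoms: none
Why: Mitsunobu etherification joins the hydrogen-bonded but sufficiently acidic phenol with the primary benzylic alcohol under neutral conditions, which spares both aryl silyl ethers and installs the O1–C2 bond and all of ring B in one operation.

**Step 5**
Reactants: 7 1-[2-{[4-(tert-butyldimethylsilyloxy)phenyl]methoxy}-4-methoxy-3-(3-methylbut-2-en-1-yl)-6-(triisopropylsilyloxy)phenyl]ethan-1-one
Product: 9 2-diazo-1-[2-{[4-(tert-butyldimethylsilyloxy)phenyl]methoxy}-4-methoxy-3-(3-methylbut-2-en-1-yl)-6-(triisopropylsilyloxy)phenyl]ethan-1-one, via trifluoroacetyl diketone 8 (not isolated)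
Conditions: LiN(SiMe3)2, THF, −78 °C; CF3CO2CH2CF3; aq NH4Cl; then MsN3, Et3N, H2O, MeCN, rt
Reagents that add atoms: methanesulfonyl azide, CS(=O)(=O)N=[N+]=[N-]
Why: Deacylating diazo transfer of the Regitz type: the kinetic lithium enolate is trifluoroacetylated in a Claisen condensation, and the activated 1,3-diketone 8 then takes the diazo group from the sulfonyl azide and loses the trifluoroacetyl group as the N-acyl sulfonamide, a sequence that works on simple methyl ketones that do not undergo direct diazo transfer.

**Step 6**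
Reactants: 9 2-diazo-1-[2-{[4-(tert-butyldimethylsilyloxy)phenyl]methoxy}-4-methoxy-3-(3-methylbut-2-en-1-yl)-6-(triisopropylsilyloxy)phenyl]ethan-1-one
Product: 10 (2S)-2-[4-(tert-butyldimethylsilyloxy)phenyl]-7-methoxy-8-(3-methylbut-2-en-1-yl)-5-(triisopropylsilyloxy)-2,3-dihydro-4H-1-benzopyran-4-one
Conditions: Rh2(BSP)4 (dirhodium tetrakis[N-(benzenesulfonyl)prolinate], 1 mol %) of the handedness that delivers the 2S product, CH2Cl2, 0 °C, slow addition of 9
Reagents that add atoms: none
Why: Loss of N2 from 9 on the dirhodium core gives an electrophilic rhodium carbenoid at the future C3, which attacks a C–H bond of the OCH2Ar group (future C2) through a three-centre, hydride-transfer-like transition state in which the C2–C3 bond forms as the hydrogen moves to C3 and the catalyst is released. The closest known reaction type is the dirhodium-carboxylate-catalysed intramolecular C–H insertion of 2-alkoxyaryl diazoketones next to the ether oxygen, which gives chroman-4-ones. Ring C closes by 1,6-insertion (carbenoid carbon counted as 1, C2 as 6), the only six-membered mode open because position 5 is the hydrogen-free ether oxygen O1. The new stereocentre C2 is set by the chiral prolinate ligand sphere, which selects one of the two enantiotopic benzylic hydrogens, and insertion occurs with retention at carbon. The step needs C–H insertion to outrun ylide formation at O1 followed by [1,2]-benzyl shift (Stevens) and any attack on the silyl ether oxygen or the prenyl olefin; the C–H bond is doubly activated by O1 and the electron-rich ring B, O1 is made a poor donor by conjugation to the ortho acyl group and by the flanking prenyl group, the other ortho oxygen is buried under triisopropylsilyl, and the olefin is out of reach of the carbenoid.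

**Step 7**
Reactants: 10 (2S)-2-[4-(tert-butyldimethylsilyloxy)phenyl]-7-methoxy-8-(3-methylbut-2-en-1-yl)-5-(triisopropylsilyloxy)-2,3-dihydro-4H-1-benzopyran-4-one
Product: 11 (2S,4R)-2-[4-(tert-butyldimethylsilyloxy)phenyl]-7-methoxy-8-(3-methylbut-2-en-1-yl)-5-(triisopropylsilyloxy)-3,4-dihydro-2H-1-benzopyran-4-ol
Conditions: (S)-Me-CBS oxazaborolidine [(S)-1-methyl-3,3-diphenyltetrahydro-1H,3H-pyrrolo[1,2-c][1,3,2]oxazaborole] (20 mol %), catecholborane, toluene, −78 °C; aq NaHCO3
Reagents that add atoms: none
Why: Corey–Bakshi–Shibata reduction: the (S)-oxazaborolidine binds the ketone with the large ring A flank away from the catalyst and delivers hydride to the face that gives the 4R carbinol, as with 1-tetralone-type aryl ketones, so that catalyst control should override the ring's own weak preference for the cis alcohol and place the hydroxyl trans to the C2 aryl group, while catecholborane at −78 °C should leave the prenyl olefin alone.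

**Step 8**
Reactants: 11 (2S,4R)-2-[4-(tert-butyldimethylsilyloxy)phenyl]-7-methoxy-8-(3-methylbut-2-en-1-yl)-5-(triisopropylsilyloxy)-3,4-dihydro-2H-1-benzopyran-4-ol
Product: 12 (2S,4R)-2-(4-hydroxyphenyl)-7-methoxy-8-(3-methylbut-2-en-1-yl)-3,4-dihydro-2H-1-benzopyran-4,5-diol
Conditions: Bu4NF, AcOH, THF, 0 °C; pH 7 buffer
Reagents that add atoms: none
Why: Fluoride-induced cleavage of both aryl silyl ethers, buffered with acetic acid, keeps the medium close to neutral, so that the benzylic C4 carbinol, which three ring oxygens make prone to ionisation by acid, and the C2 stereocentre, which a free 4'-phenoxide could open through a quinone methide under strong base, should both survive.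

**Compound list**

1 | 1-(2,6-dihydroxy-4-methoxyphenyl)ethan-1-one | CC(=O)c1c(O)cc(OC)cc1O | starting material
2 | 1-bromo-3-methylbut-2-ene (prenyl bromide) | CC(C)=CCBr | starting material
3 | 1-[2,6-dihydroxy-4-methoxy-3-(3-methylbut-2-en-1-yl)phenyl]ethan-1-one | CC(=O)c1c(O)cc(OC)c(CC=C(C)C)c1O | intermediate
4 | 1-[2-hydroxy-4-methoxy-3-(3-methylbut-2-en-1-yl)-6-(triisopropylsilyloxy)phenyl]ethan-1-one | CC(=O)c1c(O[Si](C(C)C)(C(C)C)C(C)C)cc(OC)c(CC=C(C)C)c1O | intermediate
5 | 4-(tert-butyldimethylsilyloxy)benzaldehyde | O=Cc1ccc(O[Si](C)(C)C(C)(C)C)cc1 | starting material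
6 | [4-(tert-butyldimethylsilyloxy)phenyl]methanol | OCc1ccc(O[Si](C)(C)C(C)(C)C)cc1 | intermediate
7 | 1-[2-{[4-(tert-butyldimethylsilyloxy)phenyl]methoxy}-4-methoxy-3-(3-methylbut-2-en-1-yl)-6-(triisopropylsilyloxy)phenyl]ethan-1-one | CC(=O)c1c(O[Si](C(C)C)(C(C)C)C(C)C)cc(OC)c(CC=C(C)C)c1OCc1ccc(O[Si](C)(C)C(C)(C)C)cc1 | intermediate
8 | 1-[2-{[4-(tert-butyldimethylsilyloxy)phenyl]methoxy}-4-methoxy-3-(3-methylbut-2-en-1-yl)-6-(triisopropylsilyloxy)phenyl]-4,4,4-trifluorobutane-1,3-dione (not isolated) | O=C(CC(=O)C(F)(F)F)c1c(O[Si](C(C)C)(C(C)C)C(C)C)cc(OC)c(CC=C(C)C)c1OCc1ccc(O[Si](C)(C)C(C)(C)C)cc1 | intermediate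
9 | 2-diazo-1-[2-{[4-(tert-butyldimethylsilyloxy)phenyl]methoxy}-4-methoxy-3-(3-methylbut-2-en-1-yl)-6-(triisopropylsilyloxy)phenyl]ethan-1-one | [N-]=[N+]=CC(=O)c1c(O[Si](C(C)C)(C(C)C)C(C)C)cc(OC)c(CC=C(C)C)c1OCc1ccc(O[Si](C)(C)C(C)(C)C)cc1 | intermediate
10 | (2S)-2-[4-(tert-butyldimethylsilyloxy)phenyl]-7-methoxy-8-(3-methylbut-2-en-1-yl)-5-(triisopropylsilyloxy)-2,3-dihydro-4H-1-benzopyran-4-one | COc1cc(O[Si](C(C)C)(C(C)C)C(C)C)c2c(c1CC=C(C)C)O[C@H](c1ccc(O[Si](C)(C)C(C)(C)C)cc1)CC2=O | intermediate
11 | (2S,4R)-2-[4-(tert-butyldimethylsilyloxy)phenyl]-7-methoxy-8-(3-methylbut-2-en-1-yl)-5-(triisopropylsilyloxy)-3,4-dihydro-2H-1-benzopyran-4-ol (2,4-trans) | COc1cc(O[Si](C(C)C)(C(C)C)C(C)C)c2c(c1CC=C(C)C)O[C@H](c1ccc(O[Si](C)(C)C(C)(C)C)cc1)C[C@H]2O | intermediate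
12 | (2S,4R)-2-(4-hydroxyphenyl)-7-methoxy-8-(3-methylbut-2-en-1-yl)-3,4-dihydro-2H-1-benzopyran-4,5-diol (4,5,4'-trihydroxy-7-methoxy-8-prenylflavan) | COc1cc(O)c2c(c1CC=C(C)C)O[C@H](c1ccc(O)cc1)C[C@H]2O | target

**Step count and risks**

Total step count: 8. Longest linear sequence: 7 steps (steps 1, 2, 4, 5, 6, 7, 8 from compound 1).

The three steps most likely to fail:

First, step 6. The carbenoid may be diverted into ylide formation at the ether oxygen followed by [1,2]-benzyl migration, or it may discriminate the two benzylic hydrogens poorly. The fallback sets the C2 stereocentre by asymmetric conjugate arylation of a chromone instead, so that ring C exists before ring B is attached. It sets out from phenol 4. Condensation with N,N-dimethylformamide dimethyl acetal (toluene, 90 °C) should give the enaminone (E)-3-(dimethylamino)-1-[2-hydroxy-4-methoxy-3-(3-methylbut-2-en-1-yl)-6-(triisopropylsilyloxy)phenyl]prop-2-en-1-one F1. Warming in AcOH (60 °C) should cyclise it, with loss of dimethylamine, to 7-methoxy-8-(3-methylbut-2-en-1-yl)-5-(triisopropylsilyloxy)-4H-chromen-4-one F2. Addition of commercial [4-(tert-butyldimethylsilyloxy)phenyl]boronic acid under Pd(OCOCF3)2 and t-BuPyOx [4-tert-butyl-2-(pyridin-2-yl)-4,5-dihydrooxazole, the enantiomer that leads to 2S], with NH4PF6 and H2O in ClCH2CH2Cl at 60 °C, should then give flavanone 10, where the route is rejoined.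

Second, step 7. Hydride delivery may follow the ring's own facial preference instead of the catalyst (poor facial selectivity in the mismatched pairing), or the borane may add to the prenyl olefin. The fallback uses substrate-controlled reduction followed by inversion. It sets out from 10. NaBH4 (MeOH–THF, 0 °C) should give, by axial hydride attack, the cis alcohol (2S,4S)-2-[4-(tert-butyldimethylsilyloxy)phenyl]-7-methoxy-8-(3-methylbut-2-en-1-yl)-5-(triisopropylsilyloxy)-3,4-dihydro-2H-1-benzopyran-4-ol F3. A Mitsunobu reaction with benzoic acid (PPh3, DIAD, THF, 0 °C) should invert C4 to the trans ester (2S,4R)-2-[4-(tert-butyldimethylsilyloxy)phenyl]-7-methoxy-8-(3-methylbut-2-en-1-yl)-5-(triisopropylsilyloxy)-3,4-dihydro-2H-1-benzopyran-4-yl benzoate F4. Reductive ester cleavage with LiEt3BH (THF, −78 °C), which spares the silyl ethers, should give 11, where the route is rejoined.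

Third, step 1. O-alkylation and multiple alkylation may outweigh mono C-alkylation. The fallback replaces direct C-alkylation by O-alkylation and a sigmatropic shift. It sets out from 1. Etherification with tert-butyl 2-methylbut-3-en-2-yl carbonate under Pd(PPh3)4 catalysis (THF, rt) should give the mono 1,1-dimethylallyl ether 1-[2-hydroxy-4-methoxy-6-(2-methylbut-3-en-2-yloxy)phenyl]ethan-1-one F5. Aromatic Claisen rearrangement (toluene, 110 °C) should move the allyl unit, with inversion of its ends, to the only free ortho carbon and give 3, where the route is rejoined.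

**Further compounds**

F1 | step 6 | (E)-3-(dimethylamino)-1-[2-hydroxy-4-methoxy-3-(3-methylbut-2-en-1-yl)-6-(triisopropylsilyloxy)phenyl]prop-2-en-1-one | CN(C)/C=C/C(=O)c1c(O[Si](C(C)C)(C(C)C)C(C)C)cc(OC)c(CC=C(C)C)c1O
F2 | step 6 | 7-methoxy-8-(3-methylbut-2-en-1-yl)-5-(triisopropylsilyloxy)-4H-chromen-4-one | COc1cc(O[Si](C(C)C)(C(C)C)C(C)C)c2c(c1CC=C(C)C)occc2=O
F3 | step 7 | (2S,4S)-2-[4-(tert-butyldimethylsilyloxy)phenyl]-7-methoxy-8-(3-methylbut-2-en-1-yl)-5-(triisopropylsilyloxy)-3,4-dihydro-2H-1-benzopyran-4-ol | COc1cc(O[Si](C(C)C)(C(C)C)C(C)C)c2c(c1CC=C(C)C)O[C@H](c1ccc(O[Si](C)(C)C(C)(C)C)cc1)C[C@@H]2O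
F4 | step 7 | (2S,4R)-2-[4-(tert-butyldimethylsilyloxy)phenyl]-7-methoxy-8-(3-methylbut-2-en-1-yl)-5-(triisopropylsilyloxy)-3,4-dihydro-2H-1-benzopyran-4-yl benzoate | COc1cc(O[Si](C(C)C)(C(C)C)C(C)C)c2c(c1CC=C(C)C)O[C@H](c1ccc(O[Si](C)(C)C(C)(C)C)cc1)C[C@H]2OC(=O)c1ccccc1
F5 | step 1 | 1-[2-hydroxy-4-methoxy-6-(2-methylbut-3-en-2-yloxy)phenyl]ethan-1-one | CC(=O)c1c(O)cc(OC)cc1OC(C)(C)C=C
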